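The route rests on cutting the butenolide ring (O1, lactone carbonyl C2, methyl-bearing C3, carboxyl-bearing C4, stereocentre C5) at O1–C5 and C2–C3. The feature exploited is that the O1–C2(=O) segment of this ring is a CO2 molecule clamped between a carbon that can be an enolate (C3) and one that can be an electrophile (C5). The precursor is therefore an acyclic conjugated ynone: C3 its sole α-carbon, C4 its ketone, C5≡C6 its alkyne. Silver-catalysed carboxylative cyclisation under CO2 forges both bonds in one operation and gives a (Z)-5-alkylidene tetronic acid. The C4 enol then becomes CO2H through its triflate, and asymmetric hydrogenation of C5=C6 sets C5.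

Key step: step 4

Remark on labels: O1 and C2 to C5 are the ring labels defined above, not the locants of the systematic names. C6 is the first chain carbon, the chain holds thirteen CH2 groups between C5 and the acetate oxygen, and C5 is R.
Assumption: both antipodes of the hydrogenation ligand are available, and the one that delivers H2 to the Si face of C5 is used.

Step 1
Reactants: 1 12-bromododecan-1-ol; 2 lithium acetylide ethylenediamine complex
Product: 3 tetradec-13-yn-1-ol
Conditions: 2 (3 equiv), DMSO, 0 °C to rt; aq NH4Cl
Reagents that add atoms: none
Why: SN2 alkylation of a primary bromide by lithium acetylide in a dipolar aprotic solvent; the first equivalent of 2 is consumed by the free hydroxyl, whose alkoxide is a much poorer nucleophile than the acetylide, so no protecting group is needed.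

Step 2
Reactants: 3 tetradec-13-yn-1-ol
Product: 4 tetradec-13-yn-1-yl acetate
Conditions: Ac2O, pyridine, DMAP (cat.), CH2Cl2, rt
Reagents that add atoms: acetic anhydride CC(=O)OC(C)=O
Why: DMAP-catalysed O-acylation installs the terminal acetate of the target at the outset, because every later step runs under conditions that an alkyl acetate tolerates.

Step 3
Reactants: 4 tetradec-13-yn-1-yl acetate; 5 propanoyl chloride
Product: 6 15-oxoheptadec-13-yn-1-yl acetate
Conditions: PdCl2(PPh3)2 (2 mol %), CuI (4 mol %), Et3N (1.5 equiv), THF, rt
Reagents that add atoms: none
Why: Acyl Sonogashira coupling, in which the copper acetylide of 4 transmetalates to the acylpalladium chloride formed from 5 and zerovalent palladium and reductive elimination gives the ynone under amine conditions that leave the acetate untouched.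

Step 4
Reactants: 6 15-oxoheptadec-13-yn-1-yl acetate
Product: 8 (Z)-13-(3-hydroxy-4-methyl-5-oxofuran-2(5H)-ylidene)tridecyl acetate, via β-ketocarboxylate 7 (not isolated)
Conditions: AgOAc (10 mol %), MTBD (7-methyl-1,5,7-triazabicyclo[4.4.0]dec-5-ene, 2 equiv), CO2 (2 MPa), MeCN, 25 °C; then 1 M HCl
Reagents that add atoms: carbon dioxide O=C=O
Why: MTBD reversibly deprotonates C3, the only α-carbon of the ynone, and the enolate adds to CO2 to give β-ketocarboxylate 7 (C2–C3 bond); monovalent silver then π-activates C5≡C6 and the carboxylate oxygen attacks C5 anti to the metal (O1–C5 bond), after which protodeargentation and enolisation at C4 release the tetronate. The closest known reaction type is the silver-catalysed carboxylative cyclisation of conjugated ynones and alkynyl ketones with CO2. The single ring closes in the 5-exo-dig mode. No stereocentre is created; anti oxyargentation followed by stereoretentive protonolysis fixes C5=C6 as Z, the geometry on which the later hydrogenation relies. The step needs closure at C5 (5-exo-dig) rather than at C6 (6-endo-dig) and needs the uphill carboxylation to be pulled forward: enolisation of the β-ketocarboxylate switches off the Michael polarisation of the alkyne so that ring size and silver coordination decide for C5, and irreversible cyclisation to a strongly acidic tetronic acid, held as its guanidinium salt, drains the CO2 equilibrium.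

Step 5
Reactants: 8 (Z)-13-(3-hydroxy-4-methyl-5-oxofuran-2(5H)-ylidene)tridecyl acetate
Product: 9 (Z)-13-(4-methyl-5-oxo-3-(trifluoromethylsulfonyloxy)furan-2(5H)-ylidene)tridecyl acetate
Conditions: Tf2O (1.1 equiv), iPr2NEt (1.3 equiv), CH2Cl2, −78 °C
Reagents that add atoms: trifluoromethanesulfonic anhydride O=S(=O)(OS(=O)(=O)C(F)(F)F)C(F)(F)F
Why: O-sulfonylation of the tetronate at the more nucleophilic C4 oxygen gives the vinylogous acyl triflate, the standard activation of tetronic acids for cross-coupling, at a temperature at which the enol lactone and the acetate are inert.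

Step 6
Reactants: 9 (Z)-13-(4-methyl-5-oxo-3-(trifluoromethylsulfonyloxy)furan-2(5H)-ylidene)tridecyl acetate
Product: 10 (Z)-2-(13-acetoxytridecylidene)-4-methyl-5-oxo-2,5-dihydrofuran-3-carboxylic acid
Conditions: Pd(OAc)2 (5 mol %), dppf (6 mol %), CO (1 atm), H2O (5 equiv), iPr2NEt (2.2 equiv), DMF, 25 to 40 °C; then 1 M HCl
Reagents that add atoms: carbon monoxide [C-]#[O+]; water O
Why: Palladium-catalysed hydroxycarbonylation of a vinyl triflate, in which fast oxidative addition of the electron-poor C4–OTf bond to zerovalent palladium, CO insertion and hydrolysis of the acylpalladium place CO2H on C4 without touching the Z-alkylidene or the acetate.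

Step 7
Reactants: 10 (Z)-2-(13-acetoxytridecylidene)-4-methyl-5-oxo-2,5-dihydrofuran-3-carboxylic acid
Product: 11 (R)-2-(13-acetoxytridecyl)-4-methyl-5-oxo-2,5-dihydrofuran-3-carboxylic acid
Conditions: [Ir(cod)(SpinPHOX)]BArF (1 mol %), H2 (30 bar), CH2Cl2, rt
Reagents that add atoms: none
Why: Iridium-catalysed asymmetric hydrogenation of an exocyclic enol-lactone C=C, a reaction type established for 3-ylidenephthalides and γ-alkylidene lactones with a catalyst family that also accepts free acrylic acids; the chiral N,P pocket directs 1,2-addition of H2 to the Si face of C5 of the single Z isomer and so sets R, while the tetrasubstituted, doubly acceptor-substituted C3=C4 bond is too hindered and electron-poor to bind.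

Compound list
1 | 12-bromododecan-1-ol | OCCCCCCCCCCCCBr | starting material
2 | lithium acetylide ethylenediamine complex | [Li+].[C-]#C.NCCN | starting material
3 | tetradec-13-yn-1-ol | C#CCCCCCCCCCCCCO | intermediate
4 | tetradec-13-yn-1-yl acetate | C#CCCCCCCCCCCCCOC(C)=O | intermediate
5 | propanoyl chloride | CCC(=O)Cl | starting material
6 | 15-oxoheptadec-13-yn-1-yl acetate | CCC(=O)C#CCCCCCCCCCCCCOC(C)=O | intermediate
7 | 17-acetoxy-2-methyl-3-oxoheptadec-4-ynoic acid, present as its MTBD-H carboxylate and drawn as the free acid, C3 unresolved | CC(C(=O)O)C(=O)C#CCCCCCCCCCCCCOC(C)=O | intermediate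
8 | (Z)-13-(3-hydroxy-4-methyl-5-oxofuran-2(5H)-ylidene)tridecyl acetate | CC(=O)OCCCCCCCCCCCC/C=C1\OC(=O)C(C)=C1O | intermediate
9 | (Z)-13-(4-methyl-5-oxo-3-(trifluoromethylsulfonyloxy)furan-2(5H)-ylidene)tridecyl acetate | CC(=O)OCCCCCCCCCCCC/C=C1\OC(=O)C(C)=C1OS(=O)(=O)C(F)(F)F | intermediate
10 | (Z)-2-(13-acetoxytridecylidene)-4-methyl-5-oxo-2,5-dihydrofuran-3-carboxylic acid | CC(=O)OCCCCCCCCCCCC/C=C1\OC(=O)C(C)=C1C(=O)O | intermediate
11 | (R)-2-(13-acetoxytridecyl)-4-methyl-5-oxo-2,5-dihydrofuran-3-carboxylic acid | CC(=O)OCCCCCCCCCCCCC[C@H]1OC(=O)C(C)=C1C(=O)O | target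

Total step count: 7. Longest linear sequence: 7 steps (1 to 11).

Steps most likely to fail

Step 7. Facial discrimination on a long, flexible alkylidene may be poor. Hydrogen may also add 1,4 across the C3=C4–C5=C6 diene, or the free acid may slow the catalyst. The fallback sets out from 10. Non-selective hydrogenation over Pd/C (H2, 1 atm, EtOAc, stopped after one equivalent) should give the racemic acid F1. This is resolved classically by fractional crystallisation of the 1-phenylethylammonium salt F2, using enantiopure amine of the sense that crystallises with the R acid. Acidification with 1 M HCl comes back to the route at 11. Acid from the mother liquor can be racemised through its C5 dienolate with DBU and resubmitted as F1.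

Step 4. The guanidine base may shift the propargylic C7 hydrogens, so that the ynone drifts to an allenyl ketone that silver cycloisomerises to a furan. Closure may also take the 6-endo-dig course, or decarboxylation may outrun cyclisation. The fallback sets out from 6. Soft enolisation (TMSOTf, Et3N, CH2Cl2, 0 °C) should give the isolable silyl enol ether F3. CsF in DMF under CO2 (2 MPa) with AgOAc (10 mol %) then releases the C3 enolate without any strong amine base. The acidic C3–H of the cyclised lactone supplies the proton for protodeargentation. Carboxylation and 5-exo-dig closure still occur in one operation, and after 1 M HCl the sequence comes back to the route at 8.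

Step 6. Water may add at C4 and expel triflate, so that the activating group is lost and 8 is regenerated before oxidative addition takes place. The fallback sets out from 9. Anhydrous alkoxycarbonylation (Pd(OAc)2, dppf, CO, allyl alcohol, iPr2NEt, DMF) should give the allyl ester F4. Neutral deallylation with Pd(PPh3)4 and morpholine in THF comes back to the route at 10.

Further compounds
F1 | step 7 | racemic 2-(13-acetoxytridecyl)-4-methyl-5-oxo-2,5-dihydrofuran-3-carboxylic acid | CC(=O)OCCCCCCCCCCCCCC1OC(=O)C(C)=C1C(=O)O
F2 | step 7 | 1-phenylethylammonium (R)-2-(13-acetoxytridecyl)-4-methyl-5-oxo-2,5-dihydrofuran-3-carboxylate (the SMILES omits the configuration of the enantiopure amine) | CC(=O)OCCCCCCCCCCCCC[C@H]1OC(=O)C(C)=C1C(=O)[O-].CC([NH3+])c1ccccc1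
F3 | step 4 | 15-(trimethylsilyloxy)heptadec-15-en-13-yn-1-yl acetate (E/Z mixture) | CC=C(O[Si](C)(C)C)C#CCCCCCCCCCCCCOC(C)=O
F4 | step 6 | allyl (Z)-2-(13-acetoxytridecylidene)-4-methyl-5-oxo-2,5-dihydrofuran-3-carboxylate | CC(=O)OCCCCCCCCCCCC/C=C1\OC(=O)C(C)=C1C(=O)OCC=C
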